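**Overview**

- Retrosynthetic cuts (cladiellin numbering): first the lactone bond C16–O(C3), then C15–C16 (carbonylation), the C11 ester and the C11 methyl. The cyclohexane is opened at C1–C14 and C12–C13 (Diels–Alder). The oxa-bridged bicycle is undone by cutting O–C9 and C8–C9 while O–C6 is re-formed, and the resulting pyran is opened at O–C2 and C1–C10 to reach (S)-linalool.
- Enabling feature: in the nine-membered ether ring (O, C2 to C9) the oxygen lies two carbons from the trisubstituted C6=C7 alkene, so O–C9–C8–C7(Me)=C6 is a homoallylic ether. That is the imprint of an allylic oxonium ylide [2,3] rearrangement whose ylide ring is the tetrahydrofuran (O, C2, C1, C10, C9). C1 to C8 with the C3 carbinol and the C3 and C7 methyls are the carbons of linalool.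
- Forward ring order: pyran first (carbonylative cyclisation); then the tetrahydrofuranone and the Z-oxonene together, with the pyran consumed; then the cyclohexane by Diels–Alder reaction; the seven-membered lactone last.
- Stereochemistry: C3 comes from (S)-linalool. A reagent-controlled C6 epoxide centre is relayed to C2 by cis-2,6 pyran closure and later erased. C9 and the Z alkene arise in the key step, and C1 from cycloaddition anti to the C3–C8 bridge. C14 and C10 are set by equilibration next to carbonyls, C11 by convex-face methyl addition, and C15 by catalyst-controlled hydrogenation.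

Key step: step 7

Remark: locants follow cladiellin numbering (ether oxygen between C2 and C9; cyclohexane C1, C10–C14; lactone C3–O–C16–C15–C14), which coincides with linalool numbering for C1–C8. (S)-Linalool of high enantiomeric purity is assumed to be purchasable; any (R)-material would become a separable diastereomer after the reagent-controlled epoxidation and pyran closure.

**Route**

Step 1
Reactants: 1 (S)-(+)-linalool
Product: 2 (S)-linalool triethylsilyl ether
Conditions: Et3SiOTf, 2,6-lutidine, CH2Cl2, −78 to 0 °C
Reagents that add atoms: triethylsilyl triflate, CC[Si](CC)(CC)OS(=O)(=O)C(F)(F)F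
Why: Silyl triflate with a hindered pyridine base silylates the tertiary allylic hydroxyl without ionising it (silyl ether formation), and doing this first prevents the hydroxyl from opening the epoxide of step 2 to a linalool oxide; C3 is untouched.

Step 2
Reactants: 2 (S)-linalool triethylsilyl ether
Product: 3 (3S,6S)-6,7-epoxylinalool triethylsilyl ether
Conditions: L-fructose-derived Shi ketone (enantiomer of the usual fructose catalyst, 30 mol%), Oxone (2KHSO5·KHSO4·K2SO4), K2CO3, Bu4NHSO4, MeCN/CH2(OMe)2/aq. Na2B4O7 buffer (pH 10.5), 0 °C
Reagents that add atoms: potassium peroxymonosulfate (KHSO5 of Oxone), [K+].[O-]S(=O)(=O)OO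
Why: Shi asymmetric epoxidation, in which the chiral dioxirane attacks only the electron-rich trisubstituted C6=C7 alkene (the vinyl group is far less reactive) through a spiro transition state, the L-series ketone being the enantiomer that should deliver oxygen to the face giving the 6S epoxide under reagent control.

Step 3
Reactants: 3 (3S,6S)-6,7-epoxylinalool triethylsilyl ether
Product: 4 (3S,6S)-2,6-dimethyl-6-(triethylsilyloxy)octa-1,7-dien-3-ol (C6 carbinol bearing the isopropenyl group C7=C8)
Conditions: Al(OiPr)3, PhMe, 110 °C
Reagents that add atoms: none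
Why: Aluminium isopropoxide isomerisation of a trisubstituted epoxide to an allylic alcohol, in which the Lewis-acid-bound oxirane opens at the tertiary carbon and loses a methyl proton in a syn elimination, so the C6–O bond and the 6S configuration are retained while the isopropenyl group is created.

Step 4
Reactants: 4 allylic alcohol
Product: 5 methyl 2-[(2S,3S,6S)-3-methyl-6-(prop-1-en-2-yl)-3-(triethylsilyloxy)oxan-2-yl]acetate (2,6-cis pyran ester)
Conditions: PdCl2(MeCN)2 (10 mol%), CuCl2 (3 equiv), NaOAc (3 equiv), CO (1 atm), MeOH, 0 °C to rt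
Reagents that add atoms: carbon monoxide, [C-]#[O+]; methanol, CO
Why: Semmelhack alkoxycarbonylative cyclisation, in which divalent palladium activates the vinyl group, the C6 hydroxyl adds 6-exo at C2 through a chair with the isopropenyl group and the palladated arm equatorial (2,6-cis, so C6 sets C2 as S), and CO insertion with methanolysis gives the acetate arm (C10) while CuCl2 reoxidises palladium and NaOAc buffers the acid that would threaten the silyl ether.

Step 5
Reactants: 5 2,6-cis pyran ester
Product: 6 2-[(2S,3S,6S)-3-methyl-6-(prop-1-en-2-yl)-3-(triethylsilyloxy)oxan-2-yl]acetic acid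
Conditions: LiOH·H2O, THF/MeOH/H2O, rt; then 1 M HCl to pH 4
Reagents that add atoms: lithium hydroxide, [Li+].[OH-]
Why: Saponification of an unhindered methyl ester, to which the tertiary triethylsilyl ether and the isopropenyl group are inert and in which no stereocentre can epimerise.

Step 6
Reactants: 6 pyranyl acetic acid
Product: 8 pyranyl diazoketone 1-diazo-3-[(2S,3S,6S)-3-methyl-6-(prop-1-en-2-yl)-3-(triethylsilyloxy)oxan-2-yl]propan-2-one, via isobutyl carbonic anhydride 7 (not isolated)
Conditions: i-BuOCOCl, Et3N, THF, −20 °C; then CH2N2, Et2O, 0 °C to rt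
Reagents that add atoms: diazomethane, C=[N+]=[N-]; isobutyl chloroformate, CC(C)COC(Cl)=O (its atoms are in intermediate 7 only)
Why: Acylation of diazomethane by a mixed carbonic anhydride (first stage of the Arndt–Eistert sequence) adds C9 as the diazo carbon without acid chloride formation, which spares the silyl ether.

Step 7
Reactants: 8 pyranyl diazoketone
Product: 11 Z-oxonenone (1S,2S,5Z,8S)-2,6-dimethyl-2-(triethylsilyloxy)-11-oxabicyclo[6.2.1]undec-5-en-9-one, via oxonium ylide 9 (not isolated), via E-oxonenone 10 (not isolated)
Conditions: Cu(hfacac)2 [copper bis(hexafluoroacetylacetonate), 5 mol%], CH2Cl2, reflux, slow addition of 8; then EtSH, AIBN, PhH, 80 °C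
Reagents that add atoms: none
Why: Copper-catalysed loss of nitrogen gives an electrophilic carbenoid at C9 that is captured by a lone pair of the pyran oxygen to give the bicyclic oxonium ylide 9, which undergoes a concerted suprafacial [2,3]-sigmatropic shift through a five-membered envelope (C9–O–C6–C7=C8), so that C8–C9 forms as O–C6 breaks and the double bond moves to C6=C7. The closest known reaction type is the metal-catalysed oxonium ylide formation and [2,3] ring expansion of cyclic ethers that carry a tethered diazoketone and an alkenyl group on the carbon next to oxygen. The tetrahydrofuranone (O, C2, C1, C10, C9) closes by intramolecular O–C9 bond formation at the carbenoid, the only five-membered ylide available, whereas the oxonene is not closed by cyclisation but arises by three-atom expansion of the pyran. C9 (S) is controlled by C2, because the six-carbon C3–C8 tether can only span the furanone cis and the cis-2,6 pyran holds the equatorial isopropenyl terminus gauche to the new O–C9 bond. The step needs the [2,3] shift to outrun the [1,2] shift, C–H insertion and capture by the silyl ether oxygen; this is secured by the allyl unit on the carbon next to oxygen, the absence of a migratable hydrogen next to the carbenoid, the six-membered ylide ring that the silyl ether would require, and the electron-poor copper catalyst. The ring-cis (Z) alkene should predominate, and the E isomer 10 formed beside it is funnelled to the less strained Z ketone by reversible thiyl radical addition in the second stage.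

Step 8
Reactants: 11 Z-oxonenone
Product: 12 enol triflate (C1=C10–OTf) of 11
Conditions: NaN(SiMe3)2, PhNTf2, THF, −78 °C
Reagents that add atoms: N-phenylbis(trifluoromethanesulfonimide), O=S(=O)(N(c1ccccc1)S(=O)(=O)C(F)(F)F)C(F)(F)F
Why: Kinetic deprotonation with a bulky amide removes a C1 methylene proton rather than the bridgehead C9–H, and O-sulfonylation of the enolate gives the C1=C10 enol triflate without touching C9.

Step 9
Reactants: 12 enol triflate; 13 tributyl(1-ethoxyvinyl)stannane
Product: 14 2-ethoxydiene (C1=C10–C11(OEt)=C12 on the oxa-bridged bicycle)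
Conditions: Pd(PPh3)4 (5 mol%), LiCl, THF, reflux
Reagents that add atoms: none
Why: Stille coupling of an enol triflate with an α-alkoxyvinylstannane under zerovalent palladium (LiCl assists transmetallation) forms C10–C11 and installs the electron-rich diene; no stereocentre is involved.

Step 10
Reactants: 14 2-ethoxydiene; 15 methyl vinyl ketone
Product: 16 Diels–Alder adduct (tricyclic enol ether, mixture of C14 epimers)
Conditions: PhMe, 110 °C, sealed tube, excess 15
Reagents that add atoms: none
Why: Normal-demand Diels–Alder reaction, in which the enol ether terminus C12 bonds to the β-carbon of the enone so the acetyl group lands on C14 para to the ethoxy group, and the dienophile can reach C1 only on the face opposite the C3–C8 bridge, which sets C1 (S).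

Step 11
Reactants: 16 Diels–Alder adduct (C14 epimers)
Product: 17 tricyclic enol ether with equatorial C14 acetyl (14R)
Conditions: K2CO3, MeOH, rt
Reagents that add atoms: none
Why: Base-mediated epimerisation through the ketone enolate converges the endo/exo mixture on the isomer with the acetyl group equatorial and trans to C2, which sets C14.

Step 12
Reactants: 17 tricyclic methyl ketone
Product: 18 vinyl triflate (C15(OTf)=CH2 on C14)
Conditions: KN(SiMe3)2, THF, −78 °C; then Comins' reagent, −78 °C
Reagents that add atoms: N-(5-chloropyridin-2-yl)bis(trifluoromethanesulfonimide), FC(F)(F)S(=O)(=O)N(c1ccc(Cl)cn1)S(=O)(=O)C(F)(F)F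
Why: Kinetic enolisation of the methyl ketone at the methyl group (the hindered C14–H is left alone, so C14 is not scrambled) and low-temperature trapping with a reactive triflimide gives the 1,1-disubstituted vinyl triflate, the enol ether being stable to base.

Step 13
Reactants: 18 vinyl triflate
Product: 19 2-(trimethylsilyl)ethyl acrylate (C15(=CH2)–C16 ester, enol ether intact)
Conditions: Pd(OAc)2 (5 mol%), PPh3 (10 mol%), CO (1 atm), Et3N, Me3SiCH2CH2OH, DMF, 50 °C
Reagents that add atoms: carbon monoxide, [C-]#[O+]; 2-(trimethylsilyl)ethanol, C[Si](C)(C)CCO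
Why: Palladium-catalysed alkoxycarbonylation of a vinyl triflate (oxidative addition, CO insertion, alcoholysis of the acylpalladium) adds C16 as a fluoride-labile ester.

Step 14
Reactants: 19 acrylate enol ether
Product: 20 cis-fused C11 ketone (10R)
Conditions: 1 M aq. HCl, THF, 0 °C
Reagents that add atoms: water, O
Why: Mild acid hydrolysis of the enol ether unmasks the C11 ketone, and C10, now α to the carbonyl, is protonated or equilibrated to the cis ring fusion favoured by the oxa-bridged bicycle, while the hindered tertiary silyl ether and the ester survive brief exposure at 0 °C.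

Step 15
Reactants: 20 C11 ketone
Product: 21 C11 tertiary alcohol (11R)
Conditions: MeMgBr, anhydrous CeCl3, THF, −78 °C
Reagents that add atoms: methylmagnesium bromide, C[Mg]Br
Why: Cerium-mediated Grignard 1,2-addition is selective for the ketone over the hindered α-substituted acrylate and suppresses enolisation at C10, and methyl should enter axially on the convex face anti to the axial C9 substituent, giving the 11R carbinol.

Step 16
Reactants: 21 C11 tertiary alcohol; 22 butyric anhydride
Product: 23 C11 butyrate with C14 acrylate side chain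
Conditions: DMAP, Et3N, CH2Cl2, 40 °C
Reagents that add atoms: none
Why: DMAP-catalysed acylation of a tertiary alcohol with an anhydride (nucleophilic catalysis through the acylpyridinium) at the only free hydroxyl, with the C11–O bond unbroken so that C11 is retained.

Step 17
Reactants: 23 C11 butyrate
Product: 24 hydroxy acrylic acid (free C3 hydroxyl, free C16 acid)
Conditions: Bu4NF (4 equiv), THF, 0 °C to rt; then dilute HCl to pH 4
Reagents that add atoms: none
Why: Fluoride cleaves the triethylsilyl ether and triggers β-elimination of the 2-(trimethylsilyl)ethyl ester in one operation, while the hindered tertiary butyrate is not attacked.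

Step 18
Reactants: 24 hydroxy acrylic acid
Product: 25 seco hydroxy acid (15R)
Conditions: Ru(OAc)2[(R)-BINAP] (2 mol%), H2 (60 atm), MeOH, rt
Reagents that add atoms: none
Why: Carboxylate-directed asymmetric hydrogenation of an α-substituted acrylic acid by a ruthenium–BINAP diacetate, which leaves the unactivated trisubstituted ring alkene alone, the R ligand being chosen by analogy with α-aryl- and α-cycloalkylacrylic acids to deliver hydrogen to the face that makes C15 R.

Step 19
Reactants: 25 seco hydroxy acid
Product: 27 target lactone CNP0294597.2, via Yamaguchi mixed anhydride 26 (not isolated)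
Conditions: 2,4,6-Cl3C6H2COCl, Et3N, THF, rt; then DMAP, PhMe, 80 °C, high dilution
Reagents that add atoms: 2,4,6-trichlorobenzoyl chloride, O=C(Cl)c1c(Cl)cc(Cl)cc1Cl (its atoms are in intermediate 26 only)
Why: Yamaguchi lactonisation, in which DMAP transfers the aliphatic acyl group of the mixed anhydride to the C3 tertiary hydroxyl that the trans-disposed C14 and C2 substituents hold within reach, closing the seven-membered lactone with retention at C3 and C15.

**Compound list**

1 | (S)-(+)-linalool, (3S)-3,7-dimethylocta-1,6-dien-3-ol | CC(C)=CCC[C@](C)(O)C=C | starting material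
2 | (S)-linalool triethylsilyl ether | CC(C)=CCC[C@](C)(O[Si](CC)(CC)CC)C=C | intermediate
3 | (3S,6S)-6,7-epoxylinalool triethylsilyl ether | CC1(C)O[C@H]1CC[C@](C)(O[Si](CC)(CC)CC)C=C | intermediate
4 | (3S,6S)-2,6-dimethyl-6-(triethylsilyloxy)octa-1,7-dien-3-ol | C=C(C)[C@@H](O)CC[C@](C)(O[Si](CC)(CC)CC)C=C | intermediate
5 | methyl 2-[(2S,3S,6S)-3-methyl-6-(prop-1-en-2-yl)-3-(triethylsilyloxy)oxan-2-yl]acetate (2,6-cis pyran ester) | COC(=O)C[C@@H]1O[C@H](C(C)=C)CC[C@]1(C)O[Si](CC)(CC)CC | intermediate
6 | 2-[(2S,3S,6S)-3-methyl-6-(prop-1-en-2-yl)-3-(triethylsilyloxy)oxan-2-yl]acetic acid | OC(=O)C[C@@H]1O[C@H](C(C)=C)CC[C@]1(C)O[Si](CC)(CC)CC | intermediate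
7 | isobutyl carbonic anhydride of acid 6 | CC(C)COC(=O)OC(=O)C[C@@H]1O[C@H](C(C)=C)CC[C@]1(C)O[Si](CC)(CC)CC | intermediate (not isolated)
8 | pyranyl diazoketone, 1-diazo-3-[(2S,3S,6S)-3-methyl-6-(prop-1-en-2-yl)-3-(triethylsilyloxy)oxan-2-yl]propan-2-one | [N-]=[N+]=CC(=O)C[C@@H]1O[C@H](C(C)=C)CC[C@]1(C)O[Si](CC)(CC)CC | intermediate
9 | bicyclic oxonium ylide (pyran oxygen bonded to C9, carbanion at C9 next to the C10 ketone) | O=C1C[C@H]2[C@@](C)(O[Si](CC)(CC)CC)CC[C@@H](C(C)=C)[O+]2[CH-]1 | intermediate (not isolated)
10 | E-oxonenone, the 5E isomer of 11 | O=C3[C@@H]1C/C(C)=C/CC[C@](C)(O[Si](CC)(CC)CC)[C@H](C3)O1 | intermediate (minor isomer, not isolated)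
11 | Z-oxonenone, (1S,2S,5Z,8S)-2,6-dimethyl-2-(triethylsilyloxy)-11-oxabicyclo[6.2.1]undec-5-en-9-one (C10 ketone) | O=C3[C@@H]1C/C(C)=C\CC[C@](C)(O[Si](CC)(CC)CC)[C@H](C3)O1 | intermediate
12 | enol triflate of 11 (C1=C10–OTf) | FC(F)(F)S(=O)(=O)OC=3[C@@H]1C/C(C)=C\CC[C@](C)(O[Si](CC)(CC)CC)[C@H](C=3)O1 | intermediate
13 | tributyl(1-ethoxyvinyl)stannane | CCCC[Sn](CCCC)(CCCC)C(=C)OCC | starting material
14 | 2-ethoxydiene (C1=C10–C11(OEt)=C12) on the oxa-bridged bicycle | C=C(OCC)C=3[C@@H]1C/C(C)=C\CC[C@](C)(O[Si](CC)(CC)CC)[C@H](C=3)O1 | intermediate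
15 | methyl vinyl ketone (but-3-en-2-one) | C=CC(C)=O | starting material
16 | Diels–Alder adduct, tricyclic C10=C11 enol ether with C14 acetyl, mixture of C14 epimers | CCOC=1CCC(C(C)=O)[C@H]3C=1[C@@H]1C/C(C)=C\CC[C@](C)(O[Si](CC)(CC)CC)[C@H]3O1 | intermediate
17 | tricyclic enol ether with equatorial C14 acetyl (1S,14R) | CCOC=1CC[C@@H](C(C)=O)[C@H]3C=1[C@@H]1C/C(C)=C\CC[C@](C)(O[Si](CC)(CC)CC)[C@H]3O1 | intermediate
18 | vinyl triflate, C14–C15(OTf)=CH2 | CCOC=1CC[C@@H](C(=C)OS(=O)(=O)C(F)(F)F)[C@H]3C=1[C@@H]1C/C(C)=C\CC[C@](C)(O[Si](CC)(CC)CC)[C@H]3O1 | intermediate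
19 | 2-(trimethylsilyl)ethyl acrylate on C14, enol ether intact | CCOC=1CC[C@@H](C(=C)C(=O)OCC[Si](C)(C)C)[C@H]3C=1[C@@H]1C/C(C)=C\CC[C@](C)(O[Si](CC)(CC)CC)[C@H]3O1 | intermediate
20 | cis-fused C11 ketone with C14 acrylate (10R) | O=C1CC[C@@H](C(=C)C(=O)OCC[Si](C)(C)C)[C@H]3[C@@H]1[C@@H]1C/C(C)=C\CC[C@](C)(O[Si](CC)(CC)CC)[C@H]3O1 | intermediate
21 | C11 tertiary alcohol (11R) with C14 acrylate | O[C@]1(C)CC[C@@H](C(=C)C(=O)OCC[Si](C)(C)C)[C@H]3[C@@H]1[C@@H]1C/C(C)=C\CC[C@](C)(O[Si](CC)(CC)CC)[C@H]3O1 | intermediate
22 | butyric anhydride | CCCC(=O)OC(=O)CCC | starting material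
23 | C11 butyrate with C14 acrylate side chain and C3 silyl ether | CCCC(=O)O[C@]1(C)CC[C@@H](C(=C)C(=O)OCC[Si](C)(C)C)[C@H]3[C@@H]1[C@@H]1C/C(C)=C\CC[C@](C)(O[Si](CC)(CC)CC)[C@H]3O1 | intermediate
24 | hydroxy acrylic acid (C3 hydroxyl, C15=CH2, C16 acid) | CCCC(=O)O[C@]1(C)CC[C@@H](C(=C)C(=O)O)[C@H]3[C@@H]1[C@@H]1C/C(C)=C\CC[C@](C)(O)[C@H]3O1 | intermediate
25 | seco hydroxy acid (15R) | CCCC(=O)O[C@]1(C)CC[C@@H]([C@@H](C)C(=O)O)[C@H]3[C@@H]1[C@@H]1C/C(C)=C\CC[C@](C)(O)[C@H]3O1 | intermediate
26 | 2,4,6-trichlorobenzoic mixed anhydride of 25 | CCCC(=O)O[C@]1(C)CC[C@@H]([C@@H](C)C(=O)OC(=O)c2c(Cl)cc(Cl)cc2Cl)[C@H]3[C@@H]1[C@@H]1C/C(C)=C\CC[C@](C)(O)[C@H]3O1 | intermediate (not isolated)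
27 | target lactone CNP0294597.2 | CCCC(=O)O[C@]1(C)CC[C@@H]2[C@H]3[C@@H]1[C@@H]1C/C(C)=C\CC[C@](C)(OC(=O)[C@@H]2C)[C@H]3O1 | target

**Totals**

Total step count: 19. Longest linear sequence: 19 steps from (S)-linalool 1; the stannane 13, methyl vinyl ketone 15 and butyric anhydride 22 are bought and join the main line directly.

**Steps most likely to fail**

Step 7 (key step). The ylide may undergo a Stevens [1,2] shift with ring contraction, the carbenoid may insert into a C–H bond or be captured by the silyl ether oxygen, and carbene dimerisation may compete if the addition is not slow enough. The fallback keeps the same ylide and the same bond changes but draws the carbene from another source. It sets out from pyran ester 5.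
- Reduction with i-Bu2AlH (CH2Cl2, −78 °C) should give the pyranyl acetaldehyde F1.
- Ohira–Bestmann homologation (dimethyl 1-diazo-2-oxopropylphosphonate, K2CO3, MeOH) should give the 2-propargyl pyran F2, a terminal alkyne with C9 as the terminal carbon.
- Oxidation of the alkyne with 8-methylquinoline N-oxide under Ph3PAuNTf2 catalysis (monovalent gold, 1,2-dichloroethane, rt) should generate an α-oxo gold carbene at C9 with the new oxygen on C10. The pyran oxygen adds to it, and the allylic oxonium ylide rearranges by the same [2,3] shift.
- The route is rejoined at Z-oxonenone 11, with the thiyl radical E-to-Z convergence applied as in step 7.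

Step 4. Alkoxypalladation of a vinyl group flanked by the fully substituted C3 may be slow. Methanolysis of the silyl ether, Wacker-type oxidation or erosion of the 2,6-cis selectivity could then take over. The fallback closes the same O–C2 bond by a thermodynamically controlled oxa-Michael addition. It sets out from epoxide 3.
- Ozonolysis of the vinyl group (O3, CH2Cl2, −78 °C; PPh3) should give the non-enolisable epoxy aldehyde F3.
- Wittig reaction with Ph3P=CHCO2Me should give the epoxy E-enoate F4.
- Isomerisation of the epoxide with the non-nucleophilic diethylaluminium 2,2,6,6-tetramethylpiperidide (PhH, 0 °C) should give the hydroxy E-enoate F5.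
- Catalytic KOt-Bu (THF, 0 °C) should close the pyran by reversible 6-exo addition of the C6 alkoxide to C2, equilibrating to the diequatorial 2,6-cis isomer.
- The route is rejoined at pyran ester 5.

Step 19. Acylation of the hindered tertiary C3 hydroxyl may be slow enough for the activated acid to epimerise at C15 (ketene or enol pathway) or to oligomerise. The fallback closes the lactone before C15 is a stereocentre. It sets out from hydroxy acrylic acid 24.
- The same trichlorobenzoyl activation (Et3N, then DMAP, PhMe, up to 110 °C) can be forced without stereochemical penalty on the sp2-substituted acid and should give the α-methylene lactone F6. This lactone is also what would form if the C3 alkoxide attacked the ester during step 17.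
- Chemoselective conjugate reduction of the exocyclic enoate with [(Ph3P)CuH]6 (PhMe, rt, aqueous work-up) leaves the ring alkene and the butyrate untouched. C15 is then set by protonation of the lactone enolate on the less hindered face, with base equilibration of this α-centre available as a corrective.
- The route is rejoined at target 27.

Further compounds
F1 | step 7 | pyranyl acetaldehyde, 2-[(2S,3S,6S)-3-methyl-6-(prop-1-en-2-yl)-3-(triethylsilyloxy)oxan-2-yl]acetaldehyde | O=CC[C@@H]1O[C@H](C(C)=C)CC[C@]1(C)O[Si](CC)(CC)CC
F2 | step 7 | 2-propargyl pyran (terminal alkyne) | C#CC[C@@H]1O[C@H](C(C)=C)CC[C@]1(C)O[Si](CC)(CC)CC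
F3 | step 4 | epoxy aldehyde (C2 aldehyde on the silyloxy-bearing C3) | CC1(C)O[C@H]1CC[C@](C)(O[Si](CC)(CC)CC)C=O
F4 | step 4 | epoxy E-enoate | CC1(C)O[C@H]1CC[C@](C)(O[Si](CC)(CC)CC)/C=C/C(=O)OC
F5 | step 4 | hydroxy E-enoate | C=C(C)[C@@H](O)CC[C@](C)(O[Si](CC)(CC)CC)/C=C/C(=O)OC
F6 | step 19 | α-methylene lactone (C15=CH2) | CCCC(=O)O[C@]1(C)CC[C@@H]2[C@H]3[C@@H]1[C@@H]1C/C(C)=C\CC[C@](C)(OC(=O)C2=C)[C@H]3O1
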